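The runs are calculated with constants of no real substance; noise was put on by code.

The target is what we want, so we build the flask around it, one process at a time, and ask how much side product each addition brings.

| setting | theta | gamma | epsilon | beta | dawn | dusk | spring | summer |
|---|---|---|---|---|---|---|---|---|
| starting material | 0.25 M | 0.25 M | 0.25 M | 0.50 M | 0.25 M | 0.25 M (fed, over 8.0 h) | 0.25 M | 0.25 M (in portions, 3, over 8.0 h) |
| reagent | 0.50 M | 0.25 M | 1 M | 0.50 M | 0.500 M | 0.500 M | 0.500 M (fed, over 8.0 h) | 0.500 M |
| remark | run made earlier | run made earlier | run made earlier | run made earlier | everything together at the start | all else is in the flask from the start; the feed brings no volume worth counting | all else is in the flask from the start; the feed brings no volume worth counting | first portion at the start, last at 8.0 h |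
| time |  |  |  |  | 20 h | 20 h | 20 h | 20 h |

| run | time / h | side product / % | target / % |
|---|---|---|---|
| theta | 0.667 | 2 | 50 |
| theta | 2.00 | 8 | 75 |
| theta | 3.00 | 12 | 77 |
| theta | 5.00 | 14 | 81 |
| theta | 8.00 | 21 | 81 |
| theta | 10.0 | 20 | 80 |
| theta | 12.0 | 18 | 81 |
| gamma | 0.833 | 6 | 43 |
| gamma | 2.50 | 11 | 64 |
| gamma | 5.00 | 18 | 69 |
| gamma | 6.00 | 21 | 68 |
| gamma | 10.0 | 26 | 71 |
| gamma | 12.0 | 26 | 70 |
| gamma | 15.0 | 26 | 67 |
| epsilon | 0.833 | 3 | 65 |
| epsilon | 2.50 | 10 | 84 |
| epsilon | 5.00 | 9 | 87 |
| epsilon | 6.00 | 13 | 85 |
| epsilon | 10.0 | 11 | 87 |
| epsilon | 12.0 | 11 | 86 |
| epsilon | 15.0 | 10 | 86 |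
| beta | 3.00 | 17 | 74 |
| beta | 6.00 | 24 | 69 |
| beta | 10.0 | 30 | 69 |
| beta | 12.0 | 29 | 68 |
| beta | 15.0 | 32 | 68 |

(standard deviation of a reading: 1.5 percentage points)

- in percentages every species weighs as the starting material in it: one side product counts as two

- the flask that comes out highest in amount of side product, in percent of the starting material charged, or "all alike" when all lie within 1.5 percentage points (dawn / dusk / spring / summer / all alike)
- side product at the end, in percent of the starting material charged, dawn
- side product at the end, in percent of the starting material charged, dusk
- side product at the end, in percent of the starting material charged, spring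
- side product at the end, in percent of the starting material charged, summer

Take the main step first: if each starting material in dawn takes one reagent, c_reagent goes from 0.500 M to 0.250 M and the target takes the whole charge. Now add the side process. In the runs, side product grows while target stands in the flask, and its share falls as reagent rises. We solve the reagent at both ends of the conversion and join them by their mean, the working level L. In theta L is 0.375 M. In gamma L is 0.125 M, in epsilon 0.875 M. At 12.0 h the ratio of side product to target reads 0.371 in gamma and 0.128 in epsilon, which gives an exponent on L of 0.547; we round it to 0.5. So we name a selectivity factor K, the final ratio of side product to target times the square root of L over the charged c_starting material. Theta's plateau ratio reads 0.244, so K is 0.299. Beta tests the c_starting material in K: with its L of 0.250 M, K gives a ratio of 0.422, and beta's readings at 10.0 h give 0.435.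

Last comes the feed, which in our reckoning acts through the ends of L. Dawn, dusk and summer hold the full charge of reagent from the start, so L is 0.375 M, and we reckon 19.6% side product for each. Spring starts without reagent and by the main step ends at 0.250 M, so its L is 0.125 M, a third of that. Its ratio is 0.422, and we reckon 29.7%.

The forecast names spring highest, with 20% for dawn, 20% for dusk, 27% for spring and 20% for summer, holding that “selectivity depends on target and reagent”; for spring its figure lies below ours.

Spring ends at 28.4% side product, more than dawn, dusk or summer, which hold 18.9%, 21.1% and 21.1%. Its mean c_reagent over the first 8.0 h was 0.114 M, against 0.305 M in dawn. Spring's own ratio and L give K as 0.283, against 0.299 from theta.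

    starting material + reagent → target, rate k1*[starting material]^1.5*[reagent]^0.5 (k = 3.90 M⁻¹ h⁻¹)
    starting material + target → side product (k = 0.490 M⁻¹ h⁻¹)

For the neighbour of spring charged with 1.2 M of reagent, L is 0.475 M, so K gives a ratio of 0.217 and 17.8% side product. The computed flask holds 20.8%, more than K gave, and level with the 21.1% of dusk on its 0.500 M, so at that charge spring's lead over dusk is gone.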